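**Retrosynthetic overview**
- Both pyrrole rings are revealed last, in one double reductive dehydration of a bis(3-hydroxyoxindole).
- Each aryl–C3 bond is made by adding an aryllithium of the central ring to the C3 ketone of an isatin. The isatin serves as an electrophilic equivalent of the normally nucleophilic indole C3, so two inherently nucleophilic carbons are joined.
- The two arms are differentiated by sequential Br–Li exchange on the para-dibromide of 1,2,4,5-tetramethoxybenzene.
- Ring order: the central benzene ring is bought intact; the two benzo-fused five-membered rings arrive preformed in 5-methoxyisatin and 5-hydroxyisatin. No ring is built; the two lactam rings are converted to pyrroles at the end.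

Assumption: the target has no stereocentre and no stereogenic axis (each biaryl bond is flanked by two identical OMe groups), so it is achiral. The carbinol centres of the intermediates form without control and are erased in the last step.

**Step 1**
Reactants: 1 1,2,4,5-tetramethoxybenzene
Product: 2 1,4-dibromo-2,3,5,6-tetramethoxybenzene
Conditions: NBS (2.1 equiv), MeCN, 0 °C → rt
Reagents that add atoms: N-bromosuccinimide, O=C1CCC(=O)N1Br
Why: The only two free ring positions are each flanked by two methoxy groups, so electrophilic aromatic bromination gives the para-dibromide cleanly and no stereocentre is formed.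

**Step 2**
Reactants: 2 1,4-dibromo-2,3,5,6-tetramethoxybenzene; 3 5-methoxyisatin
Product: 6 3-(4-bromo-2,3,5,6-tetramethoxyphenyl)-3-hydroxy-5-methoxyindolin-2-one (racemic), via (4-bromo-2,3,5,6-tetramethoxyphenyl)lithium 4 (not isolated), via sodium 5-methoxyisatinate 5 (not isolated)
Conditions: 2, n-BuLi (1.0 equiv), THF, −78 °C; 3 (1.1 equiv), NaH (1.15 equiv), THF, 0 °C; add 4 to 5, −78 → 0 °C; 0.5 M aq HCl, 0 °C
Reagents that add atoms: none
Why: Mono bromine–lithium exchange gives aryllithium 4, which undergoes 1,2-addition to the C3 ketone of the N-sodio isatinate (the amidate masks N–H and deactivates C2), the isatin ketone acting as a reversed-polarity indol-3-yl cation equivalent; the new carbinol centre forms racemic and is erased in step 4.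

**Step 3**
Reactants: 6 3-(4-bromo-2,3,5,6-tetramethoxyphenyl)-3-hydroxy-5-methoxyindolin-2-one; 7 5-hydroxyisatin
Product: 11 3-[4-(3,5-dihydroxy-2-oxoindolin-3-yl)-2,3,5,6-tetramethoxyphenyl]-3-hydroxy-5-methoxyindolin-2-one (two racemic diastereomers), via lithiated disodium salt 8 (not isolated), via sodium 5-(trimethylsilyloxy)isatinate 9 (not isolated), via mono-O-trimethylsilyl bis-adduct 10 (not isolated)
Conditions: 6, NaH (2.1 equiv), THF, 0 °C → rt, then t-BuLi (2.1 equiv), −78 °C; 7 (1.5 equiv), NaH (2.05 equiv per 7), THF, 0 °C, then Me3SiCl (1.0 equiv per 7); add 9 to 8, −78 → 0 °C; 0.5 M aq HCl/THF, 0 °C → rt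
Reagents that add atoms: none
Why: With O–H and N–H of 6 masked as sodium salts, the second bromine–lithium exchange gives aryllithium 8, which undergoes 1,2-addition to the C3 ketone of 9 (phenol masked in the flask as a trimethylsilyl ether that is hydrolysed in the acidic work-up), attaching the second reversed-polarity indole C3 without an isolated protecting group; the second carbinol centre forms without control and is erased in step 4.

**Step 4**
Reactants: 11 3-[4-(3,5-dihydroxy-2-oxoindolin-3-yl)-2,3,5,6-tetramethoxyphenyl]-3-hydroxy-5-methoxyindolin-2-one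
Product: 13 3-[2,3,5,6-tetramethoxy-4-(5-methoxy-1H-indol-3-yl)phenyl]-1H-indol-5-ol, via bis(3-hydroxyindoline) 12 (not isolated)
Conditions: BH3·THF (10 equiv), THF, 0 °C → reflux, Ar; MeOH, then 1 M aq HCl, rt
Reagents that add atoms: none
Why: Borane reduction of each 3-hydroxy lactam (dioxindole) gives the 3-hydroxyindoline, which dehydrates on acidic work-up to the aromatic indole, removing both carbinol stereocentres and giving the achiral target.

**Compound list**
1 | 1,2,4,5-tetramethoxybenzene | COc1cc(OC)c(OC)cc1OC | starting material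
2 | 1,4-dibromo-2,3,5,6-tetramethoxybenzene | COc1c(Br)c(OC)c(OC)c(Br)c1OC | intermediate
3 | 5-methoxyisatin (5-methoxyindoline-2,3-dione) | COc1ccc2NC(=O)C(=O)c2c1 | starting material
4 | (4-bromo-2,3,5,6-tetramethoxyphenyl)lithium, formed in the flask | [Li]c1c(OC)c(OC)c(Br)c(OC)c1OC | intermediate
5 | sodium 5-methoxy-2,3-dioxoindolin-1-ide (sodium 5-methoxyisatinate), formed in the flask | COc1ccc2[N-]C(=O)C(=O)c2c1.[Na+] | intermediate
6 | 3-(4-bromo-2,3,5,6-tetramethoxyphenyl)-3-hydroxy-5-methoxyindolin-2-one, racemic | COc1ccc2NC(=O)C(O)(c3c(OC)c(OC)c(Br)c(OC)c3OC)c2c1 | intermediate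
7 | 5-hydroxyisatin (5-hydroxyindoline-2,3-dione) | Oc1ccc2NC(=O)C(=O)c2c1 | starting material
8 | disodium alkoxide/amidate salt of 6 carrying lithium in place of bromine, racemic, formed in the flask | [Li]c1c(OC)c(OC)c(C2([O-])C(=O)[N-]c3ccc(OC)cc32)c(OC)c1OC.[Na+].[Na+] | intermediate
9 | sodium 5-(trimethylsilyloxy)-2,3-dioxoindolin-1-ide, formed in the flask | C[Si](C)(C)Oc1ccc2[N-]C(=O)C(=O)c2c1.[Na+] | intermediate
10 | 3-hydroxy-3-{4-[3-hydroxy-2-oxo-5-(trimethylsilyloxy)indolin-3-yl]-2,3,5,6-tetramethoxyphenyl}-5-methoxyindolin-2-one, diastereomer mixture, formed in the flask | COc1ccc2NC(=O)C(O)(c3c(OC)c(OC)c(C4(O)C(=O)Nc5ccc(O[Si](C)(C)C)cc54)c(OC)c3OC)c2c1 | intermediate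
11 | 3-[4-(3,5-dihydroxy-2-oxoindolin-3-yl)-2,3,5,6-tetramethoxyphenyl]-3-hydroxy-5-methoxyindolin-2-one, two racemic diastereomers | COc1ccc2NC(=O)C(O)(c3c(OC)c(OC)c(C4(O)C(=O)Nc5ccc(O)cc54)c(OC)c3OC)c2c1 | intermediate
12 | 3-[4-(3,5-dihydroxyindolin-3-yl)-2,3,5,6-tetramethoxyphenyl]-5-methoxyindolin-3-ol, diastereomer mixture, formed in the flask | COc1ccc2NCC(O)(c3c(OC)c(OC)c(C4(O)CNc5ccc(O)cc54)c(OC)c3OC)c2c1 | intermediate
13 | 3-[2,3,5,6-tetramethoxy-4-(5-methoxy-1H-indol-3-yl)phenyl]-1H-indol-5-ol (achiral) | COc1ccc2[nH]cc(-c3c(OC)c(OC)c(-c4c[nH]c5ccc(O)cc45)c(OC)c3OC)c2c1 | target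

**Step count**
Total steps: 4. Longest linear sequence: 4 steps (1 → 2 → 6 → 11 → 13); both isatins are bought.

**Steps most likely to fail**

Step 3 is the riskiest. The mixed sodium/lithium trianion 8 may be poorly soluble or be quenched, and it may attack silicon of 9 instead of the ketone. The fallback sets out from 6 and comes back at 13. Reduce 6 with BH3·THF (THF, reflux; MeOH, aq HCl) to 3-(4-bromo-2,3,5,6-tetramethoxyphenyl)-5-methoxy-1H-indole F1. Treat it with NaH and then t-BuLi (THF, −78 °C) to form the N-sodio aryllithium F2, which carries only one extra charge. Add this to sodium 5-(benzyloxy)-2,3-dioxoindolin-1-ide F4, made with NaH from bought 5-(benzyloxy)isatin F3, to obtain 5-(benzyloxy)-3-hydroxy-3-[2,3,5,6-tetramethoxy-4-(5-methoxy-1H-indol-3-yl)phenyl]indolin-2-one F5. Reduce this with BH3·THF to 5-(benzyloxy)-3-[2,3,5,6-tetramethoxy-4-(5-methoxy-1H-indol-3-yl)phenyl]-1H-indole F6, and cleave the benzyl ether with H2 and 10% Pd/C in EtOAc/MeOH to reach 13.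

Step 4 is next. The double lactam reduction next to two very hindered carbinols may stall or stop at mixed oxidation levels. The fallback sets out from 11 and comes back at 13. Ionic hydrogenation with Et3SiH and CF3CO2H in CH2Cl2 removes both tertiary hydroxyls through cations stabilised by the tetramethoxyphenyl ring, giving 3-[4-(5-hydroxy-2-oxoindolin-3-yl)-2,3,5,6-tetramethoxyphenyl]-5-methoxyindolin-2-one F7. Partial reduction of both lactams with i-Bu2AlH (excess, CH2Cl2, −78 °C → rt), followed by acidic work-up, dehydrates the resulting 2-hydroxyindolines to 13.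

Step 2 is third. Mono-exchange of 2 may not be clean, or aryllithium 4 may react sluggishly with the suspended salt 5. The fallback sets out from 1 and comes back at 6. Lithiate 1 directly between two methoxy groups (n-BuLi, THF, 0 °C → rt, directed ortho-metalation) to (2,3,5,6-tetramethoxyphenyl)lithium F8. Use 2.2 equiv of it on unprotected 3; the first equivalent only removes N–H and returns 1. This gives 3-hydroxy-5-methoxy-3-(2,3,5,6-tetramethoxyphenyl)indolin-2-one F9. Brominate its one remaining, doubly methoxy-flanked arene position with NBS (1.0 equiv, MeCN, 0 °C) to reach 6.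

**Further compounds**
F1 | step 3 | 3-(4-bromo-2,3,5,6-tetramethoxyphenyl)-5-methoxy-1H-indole | COc1ccc2[nH]cc(-c3c(OC)c(OC)c(Br)c(OC)c3OC)c2c1
F2 | step 3 | N-sodio aryllithium from F1 (lithium in place of bromine), formed in the flask | [Li]c1c(OC)c(OC)c(-c2c[n-]c3ccc(OC)cc23)c(OC)c1OC.[Na+]
F3 | step 3 | 5-(benzyloxy)isatin (bought) | O=C1Nc2ccc(OCc3ccccc3)cc2C1=O
F4 | step 3 | sodium 5-(benzyloxy)-2,3-dioxoindolin-1-ide, formed in the flask | O=C1[N-]c2ccc(OCc3ccccc3)cc2C1=O.[Na+]
F5 | step 3 | 5-(benzyloxy)-3-hydroxy-3-[2,3,5,6-tetramethoxy-4-(5-methoxy-1H-indol-3-yl)phenyl]indolin-2-one, racemic | COc1ccc2[nH]cc(-c3c(OC)c(OC)c(C4(O)C(=O)Nc5ccc(OCc6ccccc6)cc54)c(OC)c3OC)c2c1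
F6 | step 3 | 5-(benzyloxy)-3-[2,3,5,6-tetramethoxy-4-(5-methoxy-1H-indol-3-yl)phenyl]-1H-indole | COc1ccc2[nH]cc(-c3c(OC)c(OC)c(-c4c[nH]c5ccc(OCc6ccccc6)cc45)c(OC)c3OC)c2c1
F7 | step 4 | 3-[4-(5-hydroxy-2-oxoindolin-3-yl)-2,3,5,6-tetramethoxyphenyl]-5-methoxyindolin-2-one, diastereomer mixture | COc1ccc2NC(=O)C(c3c(OC)c(OC)c(C4C(=O)Nc5ccc(O)cc54)c(OC)c3OC)c2c1
F8 | step 2 | (2,3,5,6-tetramethoxyphenyl)lithium, formed in the flask | [Li]c1c(OC)c(OC)cc(OC)c1OC
F9 | step 2 | 3-hydroxy-5-methoxy-3-(2,3,5,6-tetramethoxyphenyl)indolin-2-one, racemic | COc1ccc2NC(=O)C(O)(c3c(OC)c(OC)cc(OC)c3OC)c2c1
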